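**Retrosynthetic overview**
1. The strategy rests on the benzene ring of the isoquinoline (C4a, C5, C6, C7, C8, C8a; naphthalene atoms primed). It has oxygen on C6 and C8, 1,3 to each other with C7–H between them, and the naphthyl on C5, so it is an aromatised cyclohexane-1,3-dione whose C5 can enter as an sp3 benzylic carbon.
2. Key disconnection: C4a–C5 (Michael) and C6–C7 (Claisen). This leads back to the 3-acetyl tetrahydropyridine 9 and the naphthylacetic ester 20, which give dione 22 without any biaryl coupling.
3. Ring order: the methyl-bearing naphthalene ring (C5'–C8', Stobbe/Friedel–Crafts) and the nitrogen ring (N2, C1, C8a, C4a, C4, C3; ring-closing metathesis) are made in separate branches. The carbocycle C4a–C8a is closed last and then aromatised with I2/MeOH.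
4. C3 (S) comes from L-alaninol through the N-tosyl aziridine and a vinyl Grignard opening. The nitrogen carries a tosyl group because the aromatisation releases HI in hot methanol and the O-methylation that follows needs a nitrogen without N–H; it is removed in the last step.
5. Ester 20 comes from 2-bromo-5-methoxybenzaldehyde and diethyl succinate. The bromine blocks one ortho position during naphthalene formation and is then exchanged for CH2CO2Et by a Negishi coupling with the Reformatsky reagent.

Key step: step 13

Remark: the C5–C1' biaryl axis has three ortho substituents and probably rotates slowly; the target structure defines only C3, so the route fixes C3 as S and is expected to give both rotamers about this axis.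

**Step 1**
Reactants: 1 L-alaninol
Product: 3 (2S)-2-methyl-1-tosylaziridine, via N,O-ditosyl-L-alaninol 2 (not isolated)
Conditions: TsCl (2.4 equiv), KOH, H2O/CH2Cl2, rt
Reagents that add atoms: p-toluenesulfonyl chloride, Cc1ccc(cc1)S(=O)(=O)Cl
Why: N- and O-sulfonylation followed by intramolecular SN2 displacement of the primary tosylate by the sulfonamide anion (3-exo-tet) is the standard one-pot aziridination of 1,2-amino alcohols; the stereocentre takes no part and stays S.

**Step 2**
Reactants: 3 (2S)-2-methyl-1-tosylaziridine
Product: 4 4-methyl-N-[(2S)-pent-4-en-2-yl]benzenesulfonamide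
Conditions: CH2=CHMgBr (3 equiv), CuI (0.2 equiv), THF, −40 → 0 °C; aq NH4Cl
Reagents that add atoms: vinylmagnesium bromide, C=C[Mg]Br
Why: Copper-catalysed Grignard opening of the sulfonyl-activated aziridine is an SN2 attack at the unsubstituted CH2, so the C–N stereocentre is untouched and the descriptor stays S.

**Step 3**
Reactants: 4 4-methyl-N-[(2S)-pent-4-en-2-yl]benzenesulfonamide; 5 methyl 2-(bromomethyl)prop-2-enoate
Product: 6 methyl 2-({[(2S)-pent-4-en-2-yl](tosyl)amino}methyl)prop-2-enoate
Conditions: K2CO3, MeCN, 60 °C
Reagents that add atoms: none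
Why: N-alkylation of the sulfonamide anion by the reactive allylic bromide (SN2 or SN2', both give the same product) is routine and leaves the stereocentre alone.

**Step 4**
Reactants: 6 methyl 2-({[(2S)-pent-4-en-2-yl](tosyl)amino}methyl)prop-2-enoate
Product: 7 methyl (6S)-6-methyl-1-tosyl-1,2,5,6-tetrahydropyridine-3-carboxylate
Conditions: second-generation Grubbs catalyst (H2IMes)(PCy3)Cl2Ru=CHPh (5 mol %), CH2Cl2, 40 °C
Reagents that add atoms: none
Why: Ring-closing metathesis of a terminal alkene with a 1,1-disubstituted acrylate to a six-membered trisubstituted cycloalkene is a standard closure for this ruthenium carbene and is driven by loss of ethene.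

**Step 5**
Reactants: 7 methyl (6S)-6-methyl-1-tosyl-1,2,5,6-tetrahydropyridine-3-carboxylate
Product: 8 (6S)-N-methoxy-N,6-dimethyl-1-tosyl-1,2,5,6-tetrahydropyridine-3-carboxamide
Conditions: MeNH(OMe)·HCl (2 equiv), iPrMgCl (4 equiv), THF, −20 °C
Reagents that add atoms: N,O-dimethylhydroxylamine hydrochloride, CNOC.Cl
Why: Direct aminolysis of the ester by the chloromagnesium amide (Weinreb amide formation) should be faster at −20 °C than conjugate addition to the beta-substituted acrylate.

**Step 6**
Reactants: 8 (6S)-N-methoxy-N,6-dimethyl-1-tosyl-1,2,5,6-tetrahydropyridine-3-carboxamide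
Product: 9 1-[(6S)-6-methyl-1-tosyl-1,2,5,6-tetrahydropyridin-3-yl]ethan-1-one
Conditions: MeMgBr (1.5 equiv), THF, 0 °C; aq NH4Cl
Reagents that add atoms: methylmagnesium bromide, C[Mg]Br
Why: In the Weinreb ketone synthesis the chelated tetrahedral magnesium adduct persists until work-up, so a single methyl group is delivered and the enone forms only after the Grignard reagent is quenched.

**Step 7**
Reactants: 10 2-bromo-5-methoxybenzaldehyde; 11 diethyl succinate
Product: 13 (3E)-4-(2-bromo-5-methoxyphenyl)-3-(ethoxycarbonyl)but-3-enoic acid, via paraconic ester lactone 12 (not isolated)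
Conditions: KOtBu, t-BuOH, reflux; then aq HCl
Reagents that add atoms: none
Why: In the Stobbe condensation, aldol addition, lactonisation to 12 and base-induced ring opening give the alkylidene succinic half-ester, with the E isomer (aryl cis to CH2CO2H) expected to predominate.

**Step 8**
Reactants: 13 (3E)-4-(2-bromo-5-methoxyphenyl)-3-(ethoxycarbonyl)but-3-enoic acid
Product: 15 ethyl 4-acetoxy-8-bromo-5-methoxynaphthalene-2-carboxylate, via naphthol ester 14 (not isolated)
Conditions: Ac2O, NaOAc, reflux
Reagents that add atoms: acetic anhydride, CC(=O)OC(C)=O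
Why: Intramolecular Friedel–Crafts acylation through the mixed anhydride can occur only at the free ortho carbon next to the methoxy group, because the other ortho carbon carries bromine; enolisation then gives naphthol 14, which is acetylated in the same pot.

**Step 9**
Reactants: 15 ethyl 4-acetoxy-8-bromo-5-methoxynaphthalene-2-carboxylate
Product: 16 5-bromo-3-(hydroxymethyl)-8-methoxynaphthalen-1-ol
Conditions: LiAlH4, THF, 0 °C → rt; then dilute HCl
Reagents that add atoms: none
Why: LiAlH4 reduces the ethyl ester to the primary alcohol and cleaves the aryl acetate in one operation, while the aryl bromide is inert to the hydride at this temperature.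

**Step 10**
Reactants: 16 5-bromo-3-(hydroxymethyl)-8-methoxynaphthalen-1-ol
Product: 17 (8-bromo-4,5-dimethoxynaphthalen-2-yl)methanol
Conditions: Me2SO4 (1.1 equiv), K2CO3, acetone, reflux
Reagents that add atoms: dimethyl sulfate, COS(=O)(=O)OC
Why: In this Williamson ether synthesis K2CO3 deprotonates only the naphthol, so the phenoxide is methylated and the benzylic alcohol is not.

**Step 11**
Reactants: 17 (8-bromo-4,5-dimethoxynaphthalen-2-yl)methanol
Product: 19 1-bromo-4,5-dimethoxy-7-methylnaphthalene, via benzylic mesylate 18 (not isolated)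
Conditions: MsCl, Et3N, THF, 0 °C; then LiBEt3H, 0 °C → rt
Reagents that add atoms: none
Why: Sulfonate formation followed by SN2 hydride displacement with LiBEt3H deoxygenates the benzylic alcohol, and an aryl bromide does not react with this borohydride.

**Step 12**
Reactants: 19 1-bromo-4,5-dimethoxy-7-methylnaphthalene
Product: 20 ethyl 2-(4,5-dimethoxy-7-methylnaphthalen-1-yl)acetate
Conditions: BrZnCH2CO2Et (2 equiv, THF solution), Pd2(dba)3 (2.5 mol %), XPhos (10 mol %), THF, 65 °C
Reagents that add atoms: bromo(2-ethoxy-2-oxoethyl)zinc, CCOC(=O)C[Zn]Br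
Why: This is a Negishi coupling of the aryl bromide with the Reformatsky reagent (alpha-arylation of an ester zinc enolate), in which the bulky biaryl phosphine helps oxidative addition of zerovalent palladium to the electron-rich 1-naphthyl bromide.

**Step 13**
Reactants: 9 1-[(6S)-6-methyl-1-tosyl-1,2,5,6-tetrahydropyridin-3-yl]ethan-1-one; 20 ethyl 2-(4,5-dimethoxy-7-methylnaphthalen-1-yl)acetate
Product: 22 (3S)-5-(4,5-dimethoxy-7-methylnaphthalen-1-yl)-3-methyl-2-tosyl-octahydroisoquinoline-6,8-dione, via Michael adduct keto ester 21 (not isolated)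
Conditions: NaOEt (2.2 equiv), EtOH, reflux; then aq HCl to pH 3
Reagents that add atoms: none
Why: NaOEt deprotonates 20 at its only acidic carbon (the benzylic CH2 next to the ester) and this enolate adds to the beta-carbon C4a of enone 9 (Michael addition) to give keto ester 21; proton exchange in ethanol then provides the methyl-ketone enolate, whose carbon C7 attacks the ester carbonyl C6 with loss of ethoxide (intramolecular Claisen condensation), and deprotonation of the 1,3-dione to its stabilised enolate draws the reversible steps forward. The closest known reaction type is the Michael–Claisen synthesis of cyclohexane-1,3-diones from enones and malonic or arylacetic esters (dimedone synthesis), which is also established for 1-acetylcycloalkenes. The one ring that closes, the carbocycle C4a–C5–C6–C7–C8–C8a, forms in a 6-exo-trig acyl substitution by an enolate carbon. New stereocentres arise at C4a, C5 and C8a under thermodynamic control only (equilibration through the enolates) and need no control because all three become sp2 in step 14, whereas C3 has no acidic hydrogen and keeps its C–N bond, so it stays S. The step needs chemoselectivity (ester as donor, enone as acceptor, C–C bond at C4a before acylation), and this follows from the single enolisable position of 20 and from the fact that only the six-membered dione ends as a stable enolate; opening of the nitrogen ring by beta-elimination of the sulfonamide from the C8a enolate would be reversible (aza-Michael re-closure) and does not involve C3.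

**Step 14**
Reactants: 22 (3S)-5-(4,5-dimethoxy-7-methylnaphthalen-1-yl)-3-methyl-2-tosyl-octahydroisoquinoline-6,8-dione
Product: 25 (3S)-5-(4,5-dimethoxy-7-methylnaphthalen-1-yl)-6,8-dimethoxy-3-methyl-2-tosyl-1,2,3,4-tetrahydroisoquinoline, via 6-hydroxy-8-methoxy sulfonamide 23 (not isolated), via 8-hydroxy-6-methoxy sulfonamide 24 (not isolated)
Conditions: I2 (2 equiv), MeOH, reflux; aq Na2S2O3; then Me2SO4, K2CO3, acetone, reflux
Reagents that add atoms: methanol, CO; dimethyl sulfate, COS(=O)(=O)OC
Why: Iodine in methanol takes the dione through its methyl enol ether to an alpha-iodo ketone that loses HI (halogenation–dehydrohalogenation, the known aromatisation of cyclohexane-1,3-diones to resorcinol methyl ethers); the remaining phenolic OH of either regioisomer is then methylated (Williamson), and the sulfonamide is stable to HI and has no N–H to be methylated.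

**Step 15**
Reactants: 25 (3S)-5-(4,5-dimethoxy-7-methylnaphthalen-1-yl)-6,8-dimethoxy-3-methyl-2-tosyl-1,2,3,4-tetrahydroisoquinoline
Product: 26 (3S)-5-(4,5-dimethoxy-7-methylnaphthalen-1-yl)-6,8-dimethoxy-3-methyl-1,2,3,4-tetrahydroisoquinoline (CNP0236045.1)
Conditions: Na, naphthalene, DME, −78 °C; then MeOH, aq NaHCO3
Reagents that add atoms: none
Why: Single-electron reduction of the arenesulfonyl group by sodium naphthalenide cleaves the S–N bond (reductive detosylation); at −78 °C, with the reagent added only until its green colour persists, the harder-to-reduce methoxynaphthalene and the aryl ethers should stay intact, and C3 is not involved.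

**Compound list**
1 | L-alaninol, (2S)-2-aminopropan-1-ol | C[C@H](N)CO | starting material
2 | N,O-ditosyl-L-alaninol, (2S)-2-(tosylamino)propyl 4-methylbenzenesulfonate | C[C@H](NS(=O)(=O)c1ccc(C)cc1)COS(=O)(=O)c1ccc(C)cc1 | intermediate
3 | (2S)-2-methyl-1-tosylaziridine | C[C@H]1CN1S(=O)(=O)c1ccc(C)cc1 | intermediate
4 | 4-methyl-N-[(2S)-pent-4-en-2-yl]benzenesulfonamide | C[C@H](NS(=O)(=O)c1ccc(C)cc1)CC=C | intermediate
5 | methyl 2-(bromomethyl)prop-2-enoate | C=C(CBr)C(=O)OC | starting material
6 | methyl 2-({[(2S)-pent-4-en-2-yl](tosyl)amino}methyl)prop-2-enoate | C=CC[C@H](C)N(CC(=C)C(=O)OC)S(=O)(=O)c1ccc(C)cc1 | intermediate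
7 | methyl (6S)-6-methyl-1-tosyl-1,2,5,6-tetrahydropyridine-3-carboxylate | COC(=O)C1=CC[C@H](C)N(S(=O)(=O)c2ccc(C)cc2)C1 | intermediate
8 | (6S)-N-methoxy-N,6-dimethyl-1-tosyl-1,2,5,6-tetrahydropyridine-3-carboxamide | CON(C)C(=O)C1=CC[C@H](C)N(S(=O)(=O)c2ccc(C)cc2)C1 | intermediate
9 | 1-[(6S)-6-methyl-1-tosyl-1,2,5,6-tetrahydropyridin-3-yl]ethan-1-one | CC(=O)C1=CC[C@H](C)N(S(=O)(=O)c2ccc(C)cc2)C1 | intermediate
10 | 2-bromo-5-methoxybenzaldehyde | COc1ccc(Br)c(C=O)c1 | starting material
11 | diethyl succinate | CCOC(=O)CCC(=O)OCC | starting material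
12 | ethyl 2-(2-bromo-5-methoxyphenyl)-5-oxooxolane-3-carboxylate (paraconic ester, diastereomer mixture) | CCOC(=O)C1CC(=O)OC1c1cc(OC)ccc1Br | intermediate
13 | (3E)-4-(2-bromo-5-methoxyphenyl)-3-(ethoxycarbonyl)but-3-enoic acid | CCOC(=O)/C(CC(=O)O)=C/c1cc(OC)ccc1Br | intermediate
14 | ethyl 8-bromo-4-hydroxy-5-methoxynaphthalene-2-carboxylate | CCOC(=O)c1cc(O)c2c(OC)ccc(Br)c2c1 | intermediate
15 | ethyl 4-acetoxy-8-bromo-5-methoxynaphthalene-2-carboxylate | CCOC(=O)c1cc(OC(C)=O)c2c(OC)ccc(Br)c2c1 | intermediate
16 | 5-bromo-3-(hydroxymethyl)-8-methoxynaphthalen-1-ol | OCc1cc(O)c2c(OC)ccc(Br)c2c1 | intermediate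
17 | (8-bromo-4,5-dimethoxynaphthalen-2-yl)methanol | OCc1cc(OC)c2c(OC)ccc(Br)c2c1 | intermediate
18 | (8-bromo-4,5-dimethoxynaphthalen-2-yl)methyl methanesulfonate | CS(=O)(=O)OCc1cc(OC)c2c(OC)ccc(Br)c2c1 | intermediate
19 | 1-bromo-4,5-dimethoxy-7-methylnaphthalene | Cc1cc(OC)c2c(OC)ccc(Br)c2c1 | intermediate
20 | ethyl 2-(4,5-dimethoxy-7-methylnaphthalen-1-yl)acetate | CCOC(=O)Cc1ccc(OC)c2c(OC)cc(C)cc12 | intermediate
21 | ethyl 2-[(6S)-3-acetyl-6-methyl-1-tosylpiperidin-4-yl]-2-(4,5-dimethoxy-7-methylnaphthalen-1-yl)acetate (diastereomer mixture) | CCOC(=O)C(c1ccc(OC)c2c(OC)cc(C)cc12)C1C[C@H](C)N(S(=O)(=O)c2ccc(C)cc2)CC1C(C)=O | intermediate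
22 | (3S)-5-(4,5-dimethoxy-7-methylnaphthalen-1-yl)-3-methyl-2-tosyl-octahydroisoquinoline-6,8-dione (diastereomers at C4a, C5, C8a; keto–enol tautomers) | O=C1CC(=O)C(c2ccc(OC)c3c(OC)cc(C)cc23)C2C1CN(S(=O)(=O)c1ccc(C)cc1)[C@@H](C)C2 | intermediate
23 | (3S)-5-(4,5-dimethoxy-7-methylnaphthalen-1-yl)-8-methoxy-3-methyl-2-tosyl-1,2,3,4-tetrahydroisoquinolin-6-ol | COc1cc(O)c(-c2ccc(OC)c3c(OC)cc(C)cc23)c2c1CN(S(=O)(=O)c1ccc(C)cc1)[C@@H](C)C2 | intermediate
24 | (3S)-5-(4,5-dimethoxy-7-methylnaphthalen-1-yl)-6-methoxy-3-methyl-2-tosyl-1,2,3,4-tetrahydroisoquinolin-8-ol | Oc1cc(OC)c(-c2ccc(OC)c3c(OC)cc(C)cc23)c2c1CN(S(=O)(=O)c1ccc(C)cc1)[C@@H](C)C2 | intermediate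
25 | (3S)-5-(4,5-dimethoxy-7-methylnaphthalen-1-yl)-6,8-dimethoxy-3-methyl-2-tosyl-1,2,3,4-tetrahydroisoquinoline | COc1cc(OC)c(-c2ccc(OC)c3c(OC)cc(C)cc23)c2c1CN(S(=O)(=O)c1ccc(C)cc1)[C@@H](C)C2 | intermediate
26 | (3S)-5-(4,5-dimethoxy-7-methylnaphthalen-1-yl)-6,8-dimethoxy-3-methyl-1,2,3,4-tetrahydroisoquinoline | COc1cc(OC)c(-c2ccc(OC)c3c(OC)cc(C)cc23)c2c1CN[C@@H](C)C2 | target

**Step count and risks**
Total: 15 steps. Longest linear sequence: 9 steps (steps 1–6, then 13–15; the naphthalene branch, steps 7–12 then 13–15, is equally long).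

Steps most likely to fail:

Step 13. The Michael addition to the alpha-branched, beta-substituted enone may be slow and reversible. Self-condensation of the ester, ethoxide addition, or opening of the nitrogen ring by beta-elimination of the sulfonamide could then consume material before the Claisen closure. The fallback separates the two bond formations and sets out from 20 and 9. Compound 20 is converted with LDA and Me3SiCl in THF at −78 °C into the ketene silyl acetal 1-ethoxy-2-(4,5-dimethoxy-7-methylnaphthalen-1-yl)-1-(trimethylsilyloxy)ethene F1. A Mukaiyama–Michael addition of F1 to 9 with TiCl4 in CH2Cl2 at −78 °C should give, after aqueous work-up, keto ester 21, which is isolated this time. A Dieckmann-type closure with KOtBu in THF at 0 °C then leads to 22, where the route is rejoined.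

Step 14. The iodination may stop at the carbon between the two carbonyls. Enol ether formation at C6 may be held back by the neighbouring naphthyl, so that the elimination to the arene does not start. The electron-rich arenes may also be iodinated. The fallback replaces halogenation–elimination by catalytic dehydrogenation and sets out from 22. Heating with Pd/C (10 % palladium on carbon) in refluxing mesitylene under a nitrogen stream should give the resorcinol (3S)-5-(4,5-dimethoxy-7-methylnaphthalen-1-yl)-3-methyl-2-tosyl-1,2,3,4-tetrahydroisoquinoline-6,8-diol F2; the sulfonamide tolerates this temperature. Double O-methylation of F2 with Me2SO4 (2.5 equiv) and K2CO3 in refluxing acetone returns to the route at 25.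

Step 12. Self-condensation of the zinc enolate and slow oxidative addition to the electron-rich bromide with its peri hydrogen may lead to protodebromination or unchanged 19. The fallback goes through a malonate and sets out from 19. Palladium-catalysed arylation of diethyl malonate (Pd(OAc)2, P(t-Bu)3·HBF4, K3PO4, toluene, 100 °C) should give diethyl 2-(4,5-dimethoxy-7-methylnaphthalen-1-yl)propanedioate F3. Krapcho dealkoxycarbonylation of F3 (LiCl, wet DMSO, 150 °C) returns to the route at 20.

**Further compounds**
F1 | step 13 | 1-ethoxy-2-(4,5-dimethoxy-7-methylnaphthalen-1-yl)-1-(trimethylsilyloxy)ethene | CCOC(O[Si](C)(C)C)=Cc1ccc(OC)c2c(OC)cc(C)cc12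
F2 | step 14 | (3S)-5-(4,5-dimethoxy-7-methylnaphthalen-1-yl)-3-methyl-2-tosyl-1,2,3,4-tetrahydroisoquinoline-6,8-diol | Oc1cc(O)c(-c2ccc(OC)c3c(OC)cc(C)cc23)c2c1CN(S(=O)(=O)c1ccc(C)cc1)[C@@H](C)C2
F3 | step 12 | diethyl 2-(4,5-dimethoxy-7-methylnaphthalen-1-yl)propanedioate | CCOC(=O)C(C(=O)OCC)c1ccc(OC)c2c(OC)cc(C)cc12
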